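## Retrosynthetic overview

1. Target 28 comes from hepta-O-benzyl dimer 27 by hydrogenolysis. 27 comes from a Friedel–Crafts union, as in the biosynthesis, of the C4 cation of upper 4-methoxyflavan 26 with C6 of lower flavan 15.
2. Each flavan comes from an acyclic, tyrosine-derived 1,3-diarylpropane-1,2-diol derivative whose ring A is still a plain p-alkylphenol. Ring C is closed last through the O1–C8a bond: the phenol is oxidized to a 4-methoxycyclohexa-2,5-dienone, then one acid-triggered domino (desilylation, 6-exo oxa-Michael addition of the C2 hydroxyl, loss of methanol with rearomatization) gives the flavan.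
3. Enabling feature: in ring A of the lower unit the phenolic C7–OH is para to C4a (the carbon carrying the C4 methylene), and O1 sits on C8a, ortho to C4a and meta to C7–OH. In the dienone made from that p-alkylphenol, C8a is the enone β-carbon within six-ring reach of the C2 hydroxyl, and the C4a methoxy group leaves to restore the arene. The same para relationship lets the upper unit form its C4 quinone methide.
4. Stereocentres: C3 of both units is the α-carbon of L-tyrosine. C2 is set by Cram-chelate control from one Weinreb amide 5 (hydride to ketone 8 gives anti, 2R, lower unit; aryl to aldehyde 16 gives syn, 2S, upper unit). Upper C4 is set in the union, anti to the 3-benzyloxy group.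
5. Ring order: rings A and B are brought in intact; lower ring C (step 11), upper ring C (step 17), then the interflavan bond (step 20).

Key step: step 11

Remark on the structure: the target is read as ent-epifisetinidol-(4α→6)-fisetinidol. The upper unit is (2S,3S,4R) with a 2,3-cis-3,4-trans ring C, the lower unit is (2R,3S) with a 2,3-trans ring C, and the interflavan bond runs from upper C4 to lower C6.

## Route

Step 1
Reactants: 1 L-tyrosine
Product: 2 (S)-2-hydroxy-3-(4-hydroxyphenyl)propanoic acid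
Conditions: NaNO2, 1 M aq. H2SO4, 0 °C → rt
Reagents that add atoms: water, O
Why: Diazotization of the α-amino acid (van Slyke-type deaminative hydroxylation) should go with net retention through the α-lactone (double inversion), so the S centre of tyrosine becomes C3 (S) of both flavan units.

Step 2
Reactants: 2 (S)-2-hydroxy-3-(4-hydroxyphenyl)propanoic acid
Product: 3 allyl (S)-3-[4-(allyloxy)phenyl]-2-hydroxypropanoate
Conditions: allyl bromide (2.3 equiv), K2CO3, DMF, rt
Reagents that add atoms: allyl bromide, C=CCBr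
Why: Williamson-type O-alkylation; K2CO3 deprotonates only the carboxylic acid and the phenol, so the secondary alcohol should stay free.

Step 3
Reactants: 3 allyl (S)-3-[4-(allyloxy)phenyl]-2-hydroxypropanoate
Product: 4 allyl (S)-3-[4-(allyloxy)phenyl]-2-(benzyloxy)propanoate
Conditions: BnBr, Ag2O, Et2O, rt
Reagents that add atoms: benzyl bromide, BrCc1ccccc1
Why: Ag2O-promoted benzylation (neutral Williamson etherification) of an α-hydroxy ester needs no enolate, so the stereocentre should not racemize.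

Step 4
Reactants: 4 allyl (S)-3-[4-(allyloxy)phenyl]-2-(benzyloxy)propanoate
Product: 5 (S)-3-[4-(allyloxy)phenyl]-2-(benzyloxy)-N-methoxy-N-methylpropanamide
Conditions: MeNH(OMe)·HCl, i-PrMgCl, THF, −20 °C
Reagents that add atoms: N,O-dimethylhydroxylamine hydrochloride, CNOC.Cl
Why: Aminolysis of the ester by the magnesium amide (Weinreb amide formation) at low temperature should leave the α-alkoxy stereocentre untouched.

Step 5
Reactants: 6 4-bromo-1,2-bis(benzyloxy)benzene
Product: 7 [3,4-bis(benzyloxy)phenyl]magnesium bromide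
Conditions: Mg turnings, I2 (cat.), THF, 40 °C; titrated and kept under argon as a THF stock solution
Reagents that add atoms: magnesium, [Mg]
Why: Grignard reagent formation by insertion of magnesium into the aryl C–Br bond, to which the benzyl ethers are inert; one titrated solution then serves both step 6 and step 13.

Step 6
Reactants: 5 (S)-3-[4-(allyloxy)phenyl]-2-(benzyloxy)-N-methoxy-N-methylpropanamide; 7 [3,4-bis(benzyloxy)phenyl]magnesium bromide
Product: 8 (S)-3-[4-(allyloxy)phenyl]-2-(benzyloxy)-1-[3,4-bis(benzyloxy)phenyl]propan-1-one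
Conditions: 7 (THF solution, 1.3 equiv), THF, −20 → 0 °C; aq. NH4Cl
Reagents that add atoms: none
Why: Weinreb ketone synthesis; the five-membered magnesium chelate of the tetrahedral adduct should stop the addition at the ketone, and no new stereocentre is formed.

Step 7
Reactants: 8 (S)-3-[4-(allyloxy)phenyl]-2-(benzyloxy)-1-[3,4-bis(benzyloxy)phenyl]propan-1-one
Product: 9 (1R,2S)-3-[4-(allyloxy)phenyl]-2-(benzyloxy)-1-[3,4-bis(benzyloxy)phenyl]propan-1-ol (anti)
Conditions: Zn(BH4)2, Et2O, −30 → 0 °C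
Reagents that add atoms: none
Why: Chelation-controlled reduction (Cram chelate): zinc bridges the carbonyl and the α-benzyloxy oxygen and hydride enters from the face of the α-hydrogen, which should give the anti alcohol, that is C2 (R) of the lower unit.

Step 8
Reactants: 9 (1R,2S)-3-[4-(allyloxy)phenyl]-2-(benzyloxy)-1-[3,4-bis(benzyloxy)phenyl]propan-1-ol
Product: 10 [(1R,2S)-3-[4-(allyloxy)phenyl]-2-(benzyloxy)-1-[3,4-bis(benzyloxy)phenyl]propoxy]triethylsilane
Conditions: Et3SiCl, imidazole, DMF, 0 °C → rt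
Reagents that add atoms: chlorotriethylsilane, CC[Si](Cl)(CC)CC
Why: Standard silylation; it masks the future O1 so that it cannot attack the ipso carbon (five-ring spiroether) during the dearomatization of step 10.

Step 9
Reactants: 10 [(1R,2S)-3-[4-(allyloxy)phenyl]-2-(benzyloxy)-1-[3,4-bis(benzyloxy)phenyl]propoxy]triethylsilane
Product: 11 4-[(2S,3R)-2-(benzyloxy)-3-[3,4-bis(benzyloxy)phenyl]-3-(triethylsilyloxy)propyl]phenol
Conditions: Pd(PPh3)4 (cat.), morpholine, THF, rt
Reagents that add atoms: none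
Why: Tsuji–Trost-type deallylation: zerovalent palladium ionizes the allyl aryl ether and morpholine traps the π-allyl complex, while silyl and benzyl ethers should be inert.

Step 10
Reactants: 11 4-[(2S,3R)-2-(benzyloxy)-3-[3,4-bis(benzyloxy)phenyl]-3-(triethylsilyloxy)propyl]phenol
Product: 12 4-[(2S,3R)-2-(benzyloxy)-3-[3,4-bis(benzyloxy)phenyl]-3-(triethylsilyloxy)propyl]-4-methoxycyclohexa-2,5-dien-1-one
Conditions: PhI(OAc)2, NaHCO3, MeOH, 0 °C
Reagents that add atoms: methanol, CO
Why: Oxidative dearomatization of a p-alkylphenol by the trivalent iodine reagent with methanol adding at the para carbon (quinol ether formation); the buffer keeps the silyl ether and the aryl benzyl ethers are not oxidized under these conditions.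

Step 11
Reactants: 12 4-[(2S,3R)-2-(benzyloxy)-3-[3,4-bis(benzyloxy)phenyl]-3-(triethylsilyloxy)propyl]-4-methoxycyclohexa-2,5-dien-1-one
Product: 15 (2R,3S)-3-(benzyloxy)-2-[3,4-bis(benzyloxy)phenyl]chroman-7-ol, via free carbinol 13 (not isolated), via oxa-Michael adduct 14 (not isolated)
Conditions: TsOH·H2O (0.3 equiv), MeCN–H2O (20:1), 0 → 40 °C
Reagents that add atoms: none
Why: Acid first cleaves the silyl ether to carbinol 13, whose hydroxyl adds to the β-carbon of the protonated cross-conjugated dienone (the future C8a) to give cis-fused ketone 14; enolization of 14 towards C8 and acid-assisted loss of the C4a methoxy group give a cyclohexadienyl cation that loses the C8a proton, so ring A is aromatic again with O1 on C8a and the former carbonyl as the 7-OH. The closest known reaction types are the Brønsted-acid-catalysed intramolecular oxa-Michael addition of tethered alcohols to 4,4-disubstituted cyclohexa-2,5-dienones and the conjugate addition/eliminative rearomatization that turns quinol derivatives into meta-oxygenated phenols (Thiele–Winter type); here they are run as one domino. Only ring C is closed, in the 6-exo-trig mode, and no stereocentre of 15 is created: C2 and C3 come from steps 7 and 1 and are kept because the C2–O1 bond is never broken, while the transient centres C4a and C8a of 14 disappear on aromatization. The step needs six-ring closure by O1 instead of five-ring closure by O3, which the benzyl ether on O3 secures, and it needs no choice between the two enone β-carbons, because both lead to the same arene. Mild acid and the intramolecular conjugate addition are meant to outrun the dienone–phenol alkyl shift and ionization at the benzylic C2.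

Step 12
Reactants: 5 (S)-3-[4-(allyloxy)phenyl]-2-(benzyloxy)-N-methoxy-N-methylpropanamide
Product: 16 (S)-3-[4-(allyloxy)phenyl]-2-(benzyloxy)propanal
Conditions: i-Bu2AlH, THF, −78 °C; aqueous work-up, used crude
Reagents that add atoms: none
Why: Weinreb amide reduction stops at the aldehyde stage through the stable tetrahedral aluminium chelate; immediate use should avoid epimerization of the α-alkoxy aldehyde.

Step 13
Reactants: 16 (S)-3-[4-(allyloxy)phenyl]-2-(benzyloxy)propanal; 7 [3,4-bis(benzyloxy)phenyl]magnesium bromide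
Product: 17 (1S,2S)-3-[4-(allyloxy)phenyl]-2-(benzyloxy)-1-[3,4-bis(benzyloxy)phenyl]propan-1-ol (syn)
Conditions: 16 precomplexed with MgBr2·OEt2, CH2Cl2, −78 °C; 7 (THF solution) added slowly; aq. NH4Cl
Reagents that add atoms: none
Why: Chelation-controlled Grignard addition (Cram chelate): magnesium bridges the aldehyde and the α-benzyloxy oxygen and the aryl group enters from the face of the α-hydrogen, which should give the syn alcohol, that is C2 (S) of the upper unit.

Step 14
Reactants: 17 (1S,2S)-3-[4-(allyloxy)phenyl]-2-(benzyloxy)-1-[3,4-bis(benzyloxy)phenyl]propan-1-ol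
Product: 18 [(1S,2S)-3-[4-(allyloxy)phenyl]-2-(benzyloxy)-1-[3,4-bis(benzyloxy)phenyl]propoxy]triethylsilane
Conditions: Et3SiCl, imidazole, DMF, 0 °C → rt
Reagents that add atoms: chlorotriethylsilane, CC[Si](Cl)(CC)CC
Why: Standard silylation, for the same reason as in step 8.

Step 15
Reactants: 18 [(1S,2S)-3-[4-(allyloxy)phenyl]-2-(benzyloxy)-1-[3,4-bis(benzyloxy)phenyl]propoxy]triethylsilane
Product: 19 4-[(2S,3S)-2-(benzyloxy)-3-[3,4-bis(benzyloxy)phenyl]-3-(triethylsilyloxy)propyl]phenol
Conditions: Pd(PPh3)4 (cat.), morpholine, THF, rt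
Reagents that add atoms: none
Why: Tsuji–Trost-type deallylation as in step 9.

Step 16
Reactants: 19 4-[(2S,3S)-2-(benzyloxy)-3-[3,4-bis(benzyloxy)phenyl]-3-(triethylsilyloxy)propyl]phenol
Product: 20 4-[(2S,3S)-2-(benzyloxy)-3-[3,4-bis(benzyloxy)phenyl]-3-(triethylsilyloxy)propyl]-4-methoxycyclohexa-2,5-dien-1-one
Conditions: PhI(OAc)2, NaHCO3, MeOH, 0 °C
Reagents that add atoms: methanol, CO
Why: Oxidative dearomatization of the p-alkylphenol to the quinol methyl ether as in step 10.

Step 17
Reactants: 20 4-[(2S,3S)-2-(benzyloxy)-3-[3,4-bis(benzyloxy)phenyl]-3-(triethylsilyloxy)propyl]-4-methoxycyclohexa-2,5-dien-1-one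
Product: 23 (2S,3S)-3-(benzyloxy)-2-[3,4-bis(benzyloxy)phenyl]chroman-7-ol, via free carbinol 21 (not isolated), via oxa-Michael adduct 22 (not isolated)
Conditions: TsOH·H2O (0.3 equiv), MeCN–H2O (20:1), 0 → 40 °C
Reagents that add atoms: none
Why: The same desilylation/6-exo oxa-Michael/eliminative rearomatization domino as in step 11, run in the C2-epimeric series; since the C2–O1 bond is not broken, the syn alcohol should give the 2,3-cis flavan.

Step 18
Reactants: 23 (2S,3S)-3-(benzyloxy)-2-[3,4-bis(benzyloxy)phenyl]chroman-7-ol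
Product: 25 (2S,3S,4R)-3-(benzyloxy)-2-[3,4-bis(benzyloxy)phenyl]-4-methoxychroman-7-ol, via para-quinone methide 24 (not isolated)
Conditions: DDQ (1.05 equiv), CH2Cl2–MeOH (4:1), 0 °C
Reagents that add atoms: methanol, CO
Why: Quinone dehydrogenation of a p-alkylphenol: the free 7-OH para to C4a directs DDQ to C4, and methanol adds 1,6 to the quinone methide, expected anti to the 3-benzyloxy group (the C4 configuration is lost again in step 20).

Step 19
Reactants: 25 (2S,3S,4R)-3-(benzyloxy)-2-[3,4-bis(benzyloxy)phenyl]-4-methoxychroman-7-ol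
Product: 26 (2S,3S,4R)-3,7-bis(benzyloxy)-2-[3,4-bis(benzyloxy)phenyl]-4-methoxychromane
Conditions: BnBr, K2CO3, acetone, rt
Reagents that add atoms: benzyl bromide, BrCc1ccccc1
Why: Williamson etherification of the phenol; the benzyl ether makes ring A of the electrophile less nucleophilic than ring A of 15, which should suppress self-condensation in step 20.

Step 20
Reactants: 26 (2S,3S,4R)-3,7-bis(benzyloxy)-2-[3,4-bis(benzyloxy)phenyl]-4-methoxychromane; 15 (2R,3S)-3-(benzyloxy)-2-[3,4-bis(benzyloxy)phenyl]chroman-7-ol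
Product: 27 (2S,3S,4R)-3,7-bis(benzyloxy)-2-[3,4-bis(benzyloxy)phenyl]-4-[(2R,3S)-3-(benzyloxy)-2-[3,4-bis(benzyloxy)phenyl]-7-hydroxychroman-6-yl]chromane
Conditions: BF3·OEt2 (0.5 equiv), 15 (2.5 equiv, excess recovered), CH2Cl2, −40 → 0 °C
Reagents that add atoms: none
Why: Lewis-acid Friedel–Crafts alkylation copying the biosynthetic interflavan coupling: BF3 ionizes the 4-methoxy group to the C4 cation (stabilized by O1 and the 7-benzyloxy group), C6 of 15 (ortho to the free 7-OH, para to O1, less hindered than C8) attacks, and approach anti to the axial 3-benzyloxy group should set the 3,4-trans (4R) centre.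

Step 21
Reactants: 27 hepta-O-benzyl dimer
Product: 28 ent-epifisetinidol-(4α→6)-fisetinidol (target)
Conditions: H2 (1 atm), Pd(OH)2/C, THF–MeOH (1:1), rt
Reagents that add atoms: none
Why: Hydrogenolysis of the seven benzyl ethers; the flavan C2–O1 bonds and the interflavan bond of this 5-deoxy dimer should survive, and no stereocentre is touched.

## Compound list

1 | L-tyrosine | N[C@@H](Cc1ccc(O)cc1)C(=O)O | starting material
2 | (S)-2-hydroxy-3-(4-hydroxyphenyl)propanoic acid | O[C@@H](Cc1ccc(O)cc1)C(=O)O | intermediate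
3 | allyl (S)-3-[4-(allyloxy)phenyl]-2-hydroxypropanoate | O[C@@H](Cc1ccc(OCC=C)cc1)C(=O)OCC=C | intermediate
4 | allyl (S)-3-[4-(allyloxy)phenyl]-2-(benzyloxy)propanoate | C(c1ccccc1)O[C@@H](Cc1ccc(OCC=C)cc1)C(=O)OCC=C | intermediate
5 | (S)-3-[4-(allyloxy)phenyl]-2-(benzyloxy)-N-methoxy-N-methylpropanamide | C(c1ccccc1)O[C@@H](Cc1ccc(OCC=C)cc1)C(=O)N(C)OC | intermediate
6 | 4-bromo-1,2-bis(benzyloxy)benzene | Brc1ccc(OCc2ccccc2)c(OCc2ccccc2)c1 | starting material
7 | [3,4-bis(benzyloxy)phenyl]magnesium bromide (titrated THF stock solution) | Br[Mg]c1ccc(OCc2ccccc2)c(OCc2ccccc2)c1 | intermediate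
8 | (S)-3-[4-(allyloxy)phenyl]-2-(benzyloxy)-1-[3,4-bis(benzyloxy)phenyl]propan-1-one | O=C(c1ccc(OCc2ccccc2)c(OCc2ccccc2)c1)[C@@H](OCc1ccccc1)Cc1ccc(OCC=C)cc1 | intermediate
9 | (1R,2S)-3-[4-(allyloxy)phenyl]-2-(benzyloxy)-1-[3,4-bis(benzyloxy)phenyl]propan-1-ol (anti) | O[C@H](c1ccc(OCc2ccccc2)c(OCc2ccccc2)c1)[C@@H](OCc1ccccc1)Cc1ccc(OCC=C)cc1 | intermediate
10 | [(1R,2S)-3-[4-(allyloxy)phenyl]-2-(benzyloxy)-1-[3,4-bis(benzyloxy)phenyl]propoxy]triethylsilane | CC[Si](CC)(CC)O[C@H](c1ccc(OCc2ccccc2)c(OCc2ccccc2)c1)[C@@H](OCc1ccccc1)Cc1ccc(OCC=C)cc1 | intermediate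
11 | 4-[(2S,3R)-2-(benzyloxy)-3-[3,4-bis(benzyloxy)phenyl]-3-(triethylsilyloxy)propyl]phenol | CC[Si](CC)(CC)O[C@H](c1ccc(OCc2ccccc2)c(OCc2ccccc2)c1)[C@@H](OCc1ccccc1)Cc1ccc(O)cc1 | intermediate
12 | 4-[(2S,3R)-2-(benzyloxy)-3-[3,4-bis(benzyloxy)phenyl]-3-(triethylsilyloxy)propyl]-4-methoxycyclohexa-2,5-dien-1-one | CC[Si](CC)(CC)O[C@H](c1ccc(OCc2ccccc2)c(OCc2ccccc2)c1)[C@@H](OCc1ccccc1)CC1(OC)C=CC(=O)C=C1 | intermediate
13 | 4-[(2S,3R)-2-(benzyloxy)-3-[3,4-bis(benzyloxy)phenyl]-3-hydroxypropyl]-4-methoxycyclohexa-2,5-dien-1-one | O[C@H](c1ccc(OCc2ccccc2)c(OCc2ccccc2)c1)[C@@H](OCc1ccccc1)CC1(OC)C=CC(=O)C=C1 | intermediate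
14 | (2R,3S)-3-(benzyloxy)-2-[3,4-bis(benzyloxy)phenyl]-4a-methoxy-2,3,4,4a,8,8a-hexahydro-7H-chromen-7-one (cis ring fusion, either diastereomer) | O1[C@H](c3ccc(OCc4ccccc4)c(OCc4ccccc4)c3)[C@@H](OCc3ccccc3)CC2(OC)C=CC(=O)CC12 | intermediate
15 | (2R,3S)-3-(benzyloxy)-2-[3,4-bis(benzyloxy)phenyl]chroman-7-ol | Oc1ccc2c(c1)O[C@H](c1ccc(OCc3ccccc3)c(OCc3ccccc3)c1)[C@@H](OCc1ccccc1)C2 | intermediate
16 | (S)-3-[4-(allyloxy)phenyl]-2-(benzyloxy)propanal | O=C[C@@H](OCc1ccccc1)Cc1ccc(OCC=C)cc1 | intermediate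
17 | (1S,2S)-3-[4-(allyloxy)phenyl]-2-(benzyloxy)-1-[3,4-bis(benzyloxy)phenyl]propan-1-ol (syn) | O[C@@H](c1ccc(OCc2ccccc2)c(OCc2ccccc2)c1)[C@@H](OCc1ccccc1)Cc1ccc(OCC=C)cc1 | intermediate
18 | [(1S,2S)-3-[4-(allyloxy)phenyl]-2-(benzyloxy)-1-[3,4-bis(benzyloxy)phenyl]propoxy]triethylsilane | CC[Si](CC)(CC)O[C@@H](c1ccc(OCc2ccccc2)c(OCc2ccccc2)c1)[C@@H](OCc1ccccc1)Cc1ccc(OCC=C)cc1 | intermediate
19 | 4-[(2S,3S)-2-(benzyloxy)-3-[3,4-bis(benzyloxy)phenyl]-3-(triethylsilyloxy)propyl]phenol | CC[Si](CC)(CC)O[C@@H](c1ccc(OCc2ccccc2)c(OCc2ccccc2)c1)[C@@H](OCc1ccccc1)Cc1ccc(O)cc1 | intermediate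
20 | 4-[(2S,3S)-2-(benzyloxy)-3-[3,4-bis(benzyloxy)phenyl]-3-(triethylsilyloxy)propyl]-4-methoxycyclohexa-2,5-dien-1-one | CC[Si](CC)(CC)O[C@@H](c1ccc(OCc2ccccc2)c(OCc2ccccc2)c1)[C@@H](OCc1ccccc1)CC1(OC)C=CC(=O)C=C1 | intermediate
21 | 4-[(2S,3S)-2-(benzyloxy)-3-[3,4-bis(benzyloxy)phenyl]-3-hydroxypropyl]-4-methoxycyclohexa-2,5-dien-1-one | O[C@@H](c1ccc(OCc2ccccc2)c(OCc2ccccc2)c1)[C@@H](OCc1ccccc1)CC1(OC)C=CC(=O)C=C1 | intermediate
22 | (2S,3S)-3-(benzyloxy)-2-[3,4-bis(benzyloxy)phenyl]-4a-methoxy-2,3,4,4a,8,8a-hexahydro-7H-chromen-7-one (cis ring fusion, either diastereomer) | O1[C@@H](c3ccc(OCc4ccccc4)c(OCc4ccccc4)c3)[C@@H](OCc3ccccc3)CC2(OC)C=CC(=O)CC12 | intermediate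
23 | (2S,3S)-3-(benzyloxy)-2-[3,4-bis(benzyloxy)phenyl]chroman-7-ol | Oc1ccc2c(c1)O[C@@H](c1ccc(OCc3ccccc3)c(OCc3ccccc3)c1)[C@@H](OCc1ccccc1)C2 | intermediate
24 | (2S,3S)-3-(benzyloxy)-2-[3,4-bis(benzyloxy)phenyl]-2,3-dihydro-7H-chromen-7-one (para-quinone methide) | O=C1C=C2O[C@@H](c3ccc(OCc4ccccc4)c(OCc4ccccc4)c3)[C@@H](OCc3ccccc3)C=C2C=C1 | intermediate
25 | (2S,3S,4R)-3-(benzyloxy)-2-[3,4-bis(benzyloxy)phenyl]-4-methoxychroman-7-ol | Oc1ccc2c(c1)O[C@@H](c1ccc(OCc3ccccc3)c(OCc3ccccc3)c1)[C@@H](OCc1ccccc1)[C@@H]2OC | intermediate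
26 | (2S,3S,4R)-3,7-bis(benzyloxy)-2-[3,4-bis(benzyloxy)phenyl]-4-methoxychromane | C(c1ccccc1)Oc1ccc2c(c1)O[C@@H](c1ccc(OCc3ccccc3)c(OCc3ccccc3)c1)[C@@H](OCc1ccccc1)[C@@H]2OC | intermediate
27 | (2S,3S,4R)-3,7-bis(benzyloxy)-2-[3,4-bis(benzyloxy)phenyl]-4-[(2R,3S)-3-(benzyloxy)-2-[3,4-bis(benzyloxy)phenyl]-7-hydroxychroman-6-yl]chromane (hepta-O-benzyl ether of 28, lower 7-OH free) | C(c1ccccc1)Oc1ccc2c(c1)O[C@@H](c1ccc(OCc3ccccc3)c(OCc3ccccc3)c1)[C@@H](OCc1ccccc1)[C@@H]2c1cc2c(cc1O)O[C@H](c1ccc(OCc3ccccc3)c(OCc3ccccc3)c1)[C@@H](OCc1ccccc1)C2 | intermediate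
28 | (2S,3S,4R)-2-(3,4-dihydroxyphenyl)-4-[(2R,3S)-2-(3,4-dihydroxyphenyl)-3,7-dihydroxychroman-6-yl]chromane-3,7-diol, ent-epifisetinidol-(4α→6)-fisetinidol | Oc1ccc2c(c1)O[C@@H](c1ccc(O)c(O)c1)[C@@H](O)[C@@H]2c1cc2c(cc1O)O[C@H](c1ccc(O)c(O)c1)[C@@H](O)C2 | target

## Step count

Total step count: 21 (steps 1–4 common, step 5 the aryl Grignard reagent, steps 6–11 lower unit, steps 12–19 upper unit, steps 20–21 union and deprotection).
Longest linear sequence: 14 steps (1–4, 12–19, 20, 21).

## Steps most likely to fail, with fallbacks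

Step 11 (step 17 is the same operation). What may go wrong: before the ring has closed, the free benzylic carbinol 13 stands in acid, and ionization at C2, helped by the 3,4-bis(benzyloxy)phenyl group, would erode the C2 configuration. Acid may also divert the dienone into a dienone–phenol alkyl shift, or the sequence may stop at 14. Fallback, setting out from 12 and coming back at 15: the domino is split into two stages so that the C–O bond is made without acid. Bu4NF buffered with AcOH in THF at 0 °C removes the silyl group, and the liberated hydroxyl is allowed to add to the dienone under these weakly basic conditions (K2CO3 added if needed). The cis-fused ketone 14 is isolated. Only then, with O1 already part of the tetrahydropyran ether, is methanol expelled with TsOH in toluene at 60 °C to give 15. This fallback makes no compound outside the list (F0); the same staged course through 21 and 22 would serve step 17.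

Step 18. What may go wrong: over-oxidation of the electron-rich phenol (a second dehydrogenation of 25 at C4, or oxidative coupling of the phenol with the reduced quinone) and loss of material through the reactive quinone methide. Fallback, setting out from 23 and coming back at 27: 23 is benzylated first (BnBr, K2CO3, acetone) to (2S,3S)-3,7-bis(benzyloxy)-2-[3,4-bis(benzyloxy)phenyl]chromane F1. C4 of the ether is then functionalized by hydride abstraction with DDQ in CH2Cl2 in the presence of 2-ethoxyethanol, the usual C4 activation of O-benzylated flavan-3-ols, to give the 4-(2-ethoxyethoxy) ether F2. F2 is coupled with 15 (excess) under TMSOTf in CH2Cl2 at −78 °C, which leads directly to 27.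

Step 20. What may go wrong: poor site selectivity between C6 and C8 of the free phenol 15, reversible O-alkylation, and chain growth by a second alkylation of the product. Fallback, setting out from 15 and coming back at 28: 15 is converted into its 7-O-benzyl ether, (2R,3S)-3,7-bis(benzyloxy)-2-[3,4-bis(benzyloxy)phenyl]chromane F3 (BnBr, K2CO3, acetone), in which C8 is flanked by O1 and a benzyloxy group. 26 is coupled with excess F3 under TMSOTf in CH2Cl2 at −78 °C, the usual conditions for fully benzylated flavan partners, to give the octa-O-benzyl ether of 28, F4. Hydrogenolysis as in step 21 gives 28.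

Further compounds
F0 | step 11 | none | none
F1 | step 18 | (2S,3S)-3,7-bis(benzyloxy)-2-[3,4-bis(benzyloxy)phenyl]chromane | C(c1ccccc1)Oc1ccc2c(c1)O[C@@H](c1ccc(OCc3ccccc3)c(OCc3ccccc3)c1)[C@@H](OCc1ccccc1)C2
F2 | step 18 | (2S,3S,4R)-3,7-bis(benzyloxy)-2-[3,4-bis(benzyloxy)phenyl]-4-(2-ethoxyethoxy)chromane | C(c1ccccc1)Oc1ccc2c(c1)O[C@@H](c1ccc(OCc3ccccc3)c(OCc3ccccc3)c1)[C@@H](OCc1ccccc1)[C@@H]2OCCOCC
F3 | step 20 | (2R,3S)-3,7-bis(benzyloxy)-2-[3,4-bis(benzyloxy)phenyl]chromane | C(c1ccccc1)Oc1ccc2c(c1)O[C@H](c1ccc(OCc3ccccc3)c(OCc3ccccc3)c1)[C@@H](OCc1ccccc1)C2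
F4 | step 20 | octa-O-benzyl ether of 28 (all eight hydroxyl groups benzylated, configuration as in 28) | C(c1ccccc1)Oc1ccc2c(c1)O[C@@H](c1ccc(OCc3ccccc3)c(OCc3ccccc3)c1)[C@@H](OCc1ccccc1)[C@@H]2c1cc2c(cc1OCc1ccccc1)O[C@H](c1ccc(OCc3ccccc3)c(OCc3ccccc3)c1)[C@@H](OCc1ccccc1)C2
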